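**Retrosynthetic overview**
1. Target 27 ⇐ tetra-MOM flavanonol 26 (deprotection) ⇐ seven-membered acetal 25 by an acid-catalysed O→C 1,2-shift with ring contraction (7 → 6), which forms C2–C3 and ring C and sets both ring stereocentres; 25 ⇐ α-hydroxy ketone 21 + aldehyde 24.
2. 21 ⇐ fully substituted A ring by three directed ortho-lithiations: oxetane 3 (C6 chain), lavandulyl triflate 16 (C8), glycolic acid acetonide 18 (C4/C3). O1 is kept apart from O5/O7 as a THP ether, so only O1 can enter ring C.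
3. Phloroglucinol oxygen pattern ⇐ resorcinol 1 by Ir C–H borylation/oxidation; B-ring aldehyde 24 ⇐ resorcinol by formylation.
4. Lavandulyl stereocentre ⇐ Evans dienolate alkylation (9 + 11).
5. Ring order: A ring completed first, B ring made separately, ring C closed last.

Assumption: the phosphoric acid in step 12 is used as the enantiomer that delivers the 3R product.
Assumption: 2,2-dimethyloxetane (3) and 2,2-dimethyl-1,3-dioxolan-4-one (18) are bought as such.
Assumption: the oxane (THP) acetal carbons in 8, 15, 17, 19 and 20 are uncontrolled epimer mixtures; both THP groups are removed in step 9.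

**Step 1**
Reactants: 1 resorcinol
Product: 2 1,3-bis(methoxymethoxy)benzene
Conditions: MOMCl (2.5 equiv), iPr2NEt (3 equiv), CH2Cl2, 0 °C → rt
Reagents that add atoms: chloromethyl methyl ether, COCCl
Why: Williamson-type O-alkylation of both phenols; the MOM ethers later direct ortho-lithiation and are removed by acid at the end.

**Step 2**
Reactants: 2 1,3-bis(methoxymethoxy)benzene; 3 2,2-dimethyloxetane
Product: 5 4-[2,6-bis(methoxymethoxy)phenyl]-2-methylbutan-2-ol, via aryllithium 4 (not isolated)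
Conditions: n-BuLi (1.1 equiv), THF, 0 °C, 1 h; then 3 (1.5 equiv), BF3·OEt2 (1.2 equiv), −78 °C
Reagents that add atoms: none
Why: Directed ortho-metalation occurs only between the two OMOM groups, and the aryllithium opens the BF3-activated oxetane by SN2 attack at its unhindered CH2, giving the 3-hydroxy-3-methylbutyl chain in one operation.

**Step 3**
Reactants: 5 4-[2,6-bis(methoxymethoxy)phenyl]-2-methylbutan-2-ol
Product: 7 4-(3-hydroxy-3-methylbutyl)-3,5-bis(methoxymethoxy)phenol, via aryl pinacol boronate 6 (not isolated)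
Conditions: [Ir(OMe)(cod)]2 (1.5 mol%), 4,4'-di-tert-butyl-2,2'-bipyridine (3 mol%), B2pin2 (2 equiv), THF, 80 °C; then NaOH, 30% H2O2, 0 °C
Reagents that add atoms: hydrogen peroxide, OO
Why: Sterically controlled Ir-catalysed C–H borylation takes the only ring C–H without an ortho substituent (para to the chain), and alkaline peroxide oxidation of the C–B bond gives the phenol that becomes O1.

**Step 4**
Reactants: 7 4-(3-hydroxy-3-methylbutyl)-3,5-bis(methoxymethoxy)phenol
Product: 8 2-{4-[3-methyl-3-(oxan-2-yloxy)butyl]-3,5-bis(methoxymethoxy)phenoxy}oxane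
Conditions: 3,4-dihydro-2H-pyran (5 equiv), pyridinium p-toluenesulfonate (10 mol%), CH2Cl2, 40 °C
Reagents that add atoms: 3,4-dihydro-2H-pyran, C1=COCCC1
Why: Acid-catalysed acetal formation masks O1 and the tertiary alcohol as THP ethers, which survive organolithiums and can later be removed without touching the MOM ethers.

**Step 5**
Reactants: 9 3-methylbut-2-enoyl chloride
Product: 10 (4S)-4-benzyl-3-(3-methylbut-2-enoyl)-1,3-oxazolidin-2-one
Conditions: (4S)-4-benzyl-1,3-oxazolidin-2-one, n-BuLi, THF, −78 °C; then 9, −78 → 0 °C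
Reagents that add atoms: (4S)-4-benzyl-1,3-oxazolidin-2-one, O=C1N[C@@H](Cc2ccccc2)CO1
Why: N-acylation of the lithiated Evans oxazolidinone by the acid chloride.

**Step 6**
Reactants: 10 (4S)-4-benzyl-3-(3-methylbut-2-enoyl)-1,3-oxazolidin-2-one; 11 1-bromo-3-methylbut-2-ene
Product: 13 (4S)-4-benzyl-3-[(2S)-5-methyl-2-(prop-1-en-2-yl)hex-4-enoyl]-1,3-oxazolidin-2-one, via sodium dienolate 12 (not isolated)
Conditions: NaN(SiMe3)2 (1.1 equiv), THF, −78 °C, 30 min; then 11 (3 equiv), −78 → −40 °C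
Reagents that add atoms: none
Why: Evans asymmetric alkylation: γ-deprotonation gives the chelated (Z)-dienolate, which is alkylated at the α-carbon on the face away from the benzyl group, setting the lavandulyl stereocentre (2S) and leaving the isopropenyl double bond out of conjugation.

**Step 7**
Reactants: 13 (4S)-4-benzyl-3-[(2S)-5-methyl-2-(prop-1-en-2-yl)hex-4-enoyl]-1,3-oxazolidin-2-one
Product: 14 (2S)-5-methyl-2-(prop-1-en-2-yl)hex-4-en-1-ol
Conditions: LiBH4 (1.5 equiv), MeOH (1.5 equiv), Et2O, 0 °C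
Reagents that add atoms: none
Why: Reductive cleavage of the imide by LiBH4 gives (S)-lavandulol without touching the stereocentre or the alkenes and returns the auxiliary.

**Step 8**
Reactants: 8 2-{4-[3-methyl-3-(oxan-2-yloxy)butyl]-3,5-bis(methoxymethoxy)phenoxy}oxane; 14 (2S)-5-methyl-2-(prop-1-en-2-yl)hex-4-en-1-ol
Product: 17 2-{4-[3-methyl-3-(oxan-2-yloxy)butyl]-3,5-bis(methoxymethoxy)-2-[(2R)-5-methyl-2-(prop-1-en-2-yl)hex-4-en-1-yl]phenoxy}oxane, via aryllithium 15 (not isolated), via lavandulyl triflate 16 (not isolated)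
Conditions: 8: n-BuLi (1.2 equiv), TMEDA, Et2O, 0 °C, 2 h; 14: n-BuLi (1.0 equiv), Et2O, −78 °C, then Tf2O (1.0 equiv); triflate solution added to the aryllithium at −78 °C, → 0 °C
Reagents that add atoms: none
Why: Directed ortho-metalation between the OTHP and OMOM groups, then SN2 alkylation of the aryllithium by the primary triflate, which outruns E2 at low temperature; the stereocentre is not involved and its descriptor changes from S to R only because CH2–aryl ranks below isopropenyl.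

**Step 9**
Reactants: 17 2-{4-[3-methyl-3-(oxan-2-yloxy)butyl]-3,5-bis(methoxymethoxy)-2-[(2R)-5-methyl-2-(prop-1-en-2-yl)hex-4-en-1-yl]phenoxy}oxane; 18 2,2-dimethyl-1,3-dioxolan-4-one
Product: 21 2-hydroxy-1-{2-hydroxy-5-(3-hydroxy-3-methylbutyl)-4,6-bis(methoxymethoxy)-3-[(2R)-5-methyl-2-(prop-1-en-2-yl)hex-4-en-1-yl]phenyl}ethan-1-one, via aryllithium 19 (not isolated), via THP-protected hydroxy ketone 20 (not isolated)
Conditions: s-BuLi (1.3 equiv), TMEDA, THF, −78 °C, 1 h; 18 (2 equiv), −78 °C; AcOH; then pyridinium p-toluenesulfonate (0.2 equiv), MeOH, 40 °C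
Reagents that add atoms: none
Why: The last ring C–H is lithiated (directed ortho-metalation) and the aryllithium adds once to the lactone carbonyl of the glycolic acid acetonide, whose tetrahedral adduct collapses on protonation to the α-hydroxy ketone with loss of acetone; mild acid methanolysis then removes only the two THP acetals, so O1 is free while O5 and O7 stay protected.

**Step 10**
Reactants: 1 resorcinol
Product: 23 2,4-dihydroxybenzaldehyde, via aryl iminium chloride 22 (not isolated)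
Conditions: POCl3 (1.2 equiv), DMF (1.5 equiv), MeCN, −15 → 25 °C; then H2O, 50 °C
Reagents that add atoms: N,N-dimethylformamide, CN(C)C=O; water, O
Why: Vilsmeier–Haack formylation of resorcinol para to one hydroxyl and ortho to the other, followed by hydrolysis of the iminium salt.

**Step 11**
Reactants: 23 2,4-dihydroxybenzaldehyde
Product: 24 2,4-bis(methoxymethoxy)benzaldehyde
Conditions: MOMCl (3 equiv), iPr2NEt (4 equiv), CH2Cl2, 0 → 40 °C
Reagents that add atoms: chloromethyl methyl ether, COCCl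
Why: O-alkylation (MOM protection) of both phenols keeps the B ring from acting as a nucleophile and matches the final deprotection.

**Step 12**
Reactants: 21 2-hydroxy-1-{2-hydroxy-5-(3-hydroxy-3-methylbutyl)-4,6-bis(methoxymethoxy)-3-[(2R)-5-methyl-2-(prop-1-en-2-yl)hex-4-en-1-yl]phenyl}ethan-1-one; 24 2,4-bis(methoxymethoxy)benzaldehyde
Product: 26 (2R,3R)-2-[2,4-bis(methoxymethoxy)phenyl]-3-hydroxy-6-(3-hydroxy-3-methylbutyl)-5,7-bis(methoxymethoxy)-8-[(2R)-5-methyl-2-(prop-1-en-2-yl)hex-4-en-1-yl]-2,3-dihydro-4H-chromen-4-one, via dioxepinone acetal 25 (not isolated)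
Conditions: 24 (1.2 equiv), 3,3'-bis(2,4,6-triisopropylphenyl)-1,1'-binaphthyl-2,2'-diyl hydrogen phosphate (10 mol%, antipode chosen for the 3R product), 5 Å molecular sieves, toluene, 25 °C, 6 h (acetal forms), then 50 °C, 24 h
Reagents that add atoms: none
Why: Proposed new method: the chiral phosphoric acid first condenses the phenol O1–H and the primary ketol OH of 21 with 24 to the seven-membered acetal 25 (O5 is blocked as MOM ether, so only the phenol next to the lavandulyl group can engage), then the alkyl C2–O3 bond of 25 ionises to an oxocarbenium ion stabilised by the 2,4-dialkoxyphenyl group while the freed α-hydroxy ketone enolises to its enediol, and inside the chiral phosphate ion pair C3 attacks C2 in a six-ring closure, so that C2 migrates from O3 to C3 (a 1,2 O→C shift) and the dioxepinone contracts to the chromanone, the catalyst fixing C3 as R and C2 closing trans (diequatorial, still correctable by reversible benzylic C–O ionisation); closest known reaction types are the Petasis–Ferrier O→C rearrangement with its chiral phosphoric acid catalysed aza variant and the ring-contracting [1,2]-Wittig rearrangement of cyclic benzylic ethers.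

**Step 13**
Reactants: 26 (2R,3R)-2-[2,4-bis(methoxymethoxy)phenyl]-3-hydroxy-6-(3-hydroxy-3-methylbutyl)-5,7-bis(methoxymethoxy)-8-[(2R)-5-methyl-2-(prop-1-en-2-yl)hex-4-en-1-yl]-2,3-dihydro-4H-chromen-4-one
Product: 27 (2R,3R)-2-(2,4-dihydroxyphenyl)-3,5,7-trihydroxy-6-(3-hydroxy-3-methylbutyl)-8-[(2R)-5-methyl-2-(prop-1-en-2-yl)hex-4-en-1-yl]-2,3-dihydro-4H-chromen-4-one
Conditions: 3 M aq. HCl/MeOH (1:5), 40 °C, 3 h
Reagents that add atoms: none
Why: Acid-catalysed methanolysis of the four aryl MOM acetals under conditions mild enough for the alkenes and the tertiary alcohol; C3 is untouched and the trans C2 configuration is the thermodynamic one.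

**Compound list**
1 | resorcinol | Oc1cccc(O)c1 | starting material
2 | 1,3-bis(methoxymethoxy)benzene | COCOc1cccc(OCOC)c1 | intermediate
3 | 2,2-dimethyloxetane | CC1(C)CCO1 | starting material
4 | [2,6-bis(methoxymethoxy)phenyl]lithium | [Li]c1c(OCOC)cccc1OCOC | intermediate (not isolated)
5 | 4-[2,6-bis(methoxymethoxy)phenyl]-2-methylbutan-2-ol | CC(C)(O)CCc1c(OCOC)cccc1OCOC | intermediate
6 | 4-[2,6-bis(methoxymethoxy)-4-(4,4,5,5-tetramethyl-1,3,2-dioxaborolan-2-yl)phenyl]-2-methylbutan-2-ol | CC(C)(O)CCc1c(OCOC)cc(B2OC(C)(C)C(C)(C)O2)cc1OCOC | intermediate (not isolated)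
7 | 4-(3-hydroxy-3-methylbutyl)-3,5-bis(methoxymethoxy)phenol | CC(C)(O)CCc1c(OCOC)cc(O)cc1OCOC | intermediate
8 | 2-{4-[3-methyl-3-(oxan-2-yloxy)butyl]-3,5-bis(methoxymethoxy)phenoxy}oxane (bis-THP ether of 7, acetal carbons unspecified) | CC(C)(OC1CCCCO1)CCc1c(OCOC)cc(OC2CCCCO2)cc1OCOC | intermediate
9 | 3-methylbut-2-enoyl chloride | CC(C)=CC(=O)Cl | starting material
10 | (4S)-4-benzyl-3-(3-methylbut-2-enoyl)-1,3-oxazolidin-2-one | CC(C)=CC(=O)N1C(=O)OC[C@@H]1Cc1ccccc1 | intermediate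
11 | 1-bromo-3-methylbut-2-ene (prenyl bromide) | CC(C)=CCBr | starting material
12 | sodium (Z)-dienolate of 10 | [Na+].C=C(C)/C=C(\[O-])N1C(=O)OC[C@@H]1Cc1ccccc1 | intermediate (not isolated)
13 | (4S)-4-benzyl-3-[(2S)-5-methyl-2-(prop-1-en-2-yl)hex-4-enoyl]-1,3-oxazolidin-2-one | C=C(C)[C@H](CC=C(C)C)C(=O)N1C(=O)OC[C@@H]1Cc1ccccc1 | intermediate
14 | (2S)-5-methyl-2-(prop-1-en-2-yl)hex-4-en-1-ol, (S)-lavandulol | C=C(C)[C@H](CC=C(C)C)CO | intermediate
15 | aryllithium of 8 (lithium at C2 of the phenoxy ring, between OTHP and OMOM) | CC(C)(OC1CCCCO1)CCc1c(OCOC)cc(OC2CCCCO2)c([Li])c1OCOC | intermediate (not isolated)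
16 | (2S)-5-methyl-2-(prop-1-en-2-yl)hex-4-en-1-yl trifluoromethanesulfonate | C=C(C)[C@H](CC=C(C)C)COS(=O)(=O)C(F)(F)F | intermediate (not isolated)
17 | 2-{4-[3-methyl-3-(oxan-2-yloxy)butyl]-3,5-bis(methoxymethoxy)-2-[(2R)-5-methyl-2-(prop-1-en-2-yl)hex-4-en-1-yl]phenoxy}oxane | CC(C)(OC1CCCCO1)CCc1c(OCOC)cc(OC2CCCCO2)c(C[C@@H](CC=C(C)C)C(C)=C)c1OCOC | intermediate
18 | 2,2-dimethyl-1,3-dioxolan-4-one | CC1(C)OCC(=O)O1 | starting material
19 | aryllithium of 17 (lithium at C6 of the phenoxy ring) | CC(C)(OC1CCCCO1)CCc1c(OCOC)c([Li])c(OC2CCCCO2)c(C[C@@H](CC=C(C)C)C(C)=C)c1OCOC | intermediate (not isolated)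
20 | 2-hydroxy-1-{5-[3-methyl-3-(oxan-2-yloxy)butyl]-4,6-bis(methoxymethoxy)-3-[(2R)-5-methyl-2-(prop-1-en-2-yl)hex-4-en-1-yl]-2-(oxan-2-yloxy)phenyl}ethan-1-one | CC(C)(OC1CCCCO1)CCc1c(OCOC)c(C(=O)CO)c(OC2CCCCO2)c(C[C@@H](CC=C(C)C)C(C)=C)c1OCOC | intermediate (not isolated)
21 | 2-hydroxy-1-{2-hydroxy-5-(3-hydroxy-3-methylbutyl)-4,6-bis(methoxymethoxy)-3-[(2R)-5-methyl-2-(prop-1-en-2-yl)hex-4-en-1-yl]phenyl}ethan-1-one | CC(C)(O)CCc1c(OCOC)c(C(=O)CO)c(O)c(C[C@@H](CC=C(C)C)C(C)=C)c1OCOC | intermediate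
22 | N-[(2,4-dihydroxyphenyl)methylidene]-N-methylmethanaminium chloride | C[N+](C)=Cc1ccc(O)cc1O.[Cl-] | intermediate (not isolated)
23 | 2,4-dihydroxybenzaldehyde | O=Cc1ccc(O)cc1O | intermediate
24 | 2,4-bis(methoxymethoxy)benzaldehyde | COCOc1ccc(C=O)c(OCOC)c1 | intermediate
25 | 2-[2,4-bis(methoxymethoxy)phenyl]-7-(3-hydroxy-3-methylbutyl)-6,8-bis(methoxymethoxy)-9-[(2R)-5-methyl-2-(prop-1-en-2-yl)hex-4-en-1-yl]-4H-1,3-benzodioxepin-5-one (both C2 epimers) | O=C1COC(c2ccc(OCOC)cc2OCOC)Oc2c(C[C@@H](CC=C(C)C)C(C)=C)c(OCOC)c(CCC(C)(C)O)c(OCOC)c12 | intermediate (not isolated)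
26 | (2R,3R)-2-[2,4-bis(methoxymethoxy)phenyl]-3-hydroxy-6-(3-hydroxy-3-methylbutyl)-5,7-bis(methoxymethoxy)-8-[(2R)-5-methyl-2-(prop-1-en-2-yl)hex-4-en-1-yl]-2,3-dihydro-4H-chromen-4-one | C=C(C)[C@H](CC=C(C)C)Cc1c(OCOC)c(CCC(C)(C)O)c(OCOC)c2c1O[C@H](c1ccc(OCOC)cc1OCOC)[C@@H](O)C2=O | intermediate
27 | (2R,3R)-2-(2,4-dihydroxyphenyl)-3,5,7-trihydroxy-6-(3-hydroxy-3-methylbutyl)-8-[(2R)-5-methyl-2-(prop-1-en-2-yl)hex-4-en-1-yl]-2,3-dihydro-4H-chromen-4-one | C=C(C)[C@H](CC=C(C)C)Cc1c(O)c(CCC(C)(C)O)c(O)c2c1O[C@H](c1ccc(O)cc1O)[C@@H](O)C2=O | target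

**Step count**
Total: 13 steps. Longest linear sequence: 8 steps (1, 2, 3, 4, 8, 9, 12, 13, from resorcinol).

**Steps most likely to fail and their fallbacks**

Step 12 (the proposed new ring contraction). The acetal may stall or hydrolyse, the closure may give low enantioselectivity, or C3 may erode by enolisation. The fallback uses known chalcone epoxide chemistry and sets out from 17 and 24. Horner–Wadsworth–Emmons reaction of 24 with diethyl {2-[methoxy(methyl)amino]-2-oxoethyl}phosphonate (NaH, THF) gives (E)-3-[2,4-bis(methoxymethoxy)phenyl]-N-methoxy-N-methylprop-2-enamide F1. Aryllithium 19, made from 17 as in step 9, is acylated by F1 to the THP-protected chalcone F2. Juliá–Colonna epoxidation (poly-L-leucine, urea–hydrogen peroxide, DBU, THF) gives the (αR,βS)-epoxy ketone F3. Pyridinium p-toluenesulfonate in i-PrOH at 50 °C then removes both THP groups, and the freed O1 phenol opens the epoxide at the benzylic carbon with inversion (6-endo). This gives 26, where the route is rejoined.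

Step 8 (aryl–lavandulyl bond). The hindered aryllithium may act as a base on the β-branched triflate (E2) instead of alkylating. The fallback is a Pd-catalysed Negishi coupling and sets out from 8 and 14. Aryllithium 15 is quenched with iodine to give the aryl iodide F4. Alcohol 14 is converted with I2, PPh3 and imidazole into (2S)-1-iodo-5-methyl-2-(prop-1-en-2-yl)hex-4-ene F5, and zinc dust with LiCl in THF turns this into the alkylzinc iodide F6. Coupling of F4 and F6 with Pd(OAc)2 and 2-dicyclohexylphosphino-2',6'-dimethoxybiphenyl in THF at 50 °C gives 17, where the route is rejoined.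

Step 9 (hydroxyacetylation). The aryllithium may deprotonate the enolisable lactone 18 instead of adding to it. The fallback sets out from 17. Aryllithium 19 is acylated with 2-chloro-N-methoxy-N-methylacetamide (THF, −78 °C) to give the chloromethyl ketone F7. Sodium formate in aqueous ethanol at 80 °C displaces chloride to give the formate ester F8, which is hydrolysed in the same flask. This gives 20, which is carried on to 21 with pyridinium p-toluenesulfonate in MeOH as in step 9.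

**Further compounds**
F1 | step 12 | (E)-3-[2,4-bis(methoxymethoxy)phenyl]-N-methoxy-N-methylprop-2-enamide | CON(C)C(=O)/C=C/c1ccc(OCOC)cc1OCOC
F2 | step 12 | (E)-3-[2,4-bis(methoxymethoxy)phenyl]-1-{5-[3-methyl-3-(oxan-2-yloxy)butyl]-4,6-bis(methoxymethoxy)-3-[(2R)-5-methyl-2-(prop-1-en-2-yl)hex-4-en-1-yl]-2-(oxan-2-yloxy)phenyl}prop-2-en-1-one | CC(C)(OC1CCCCO1)CCc1c(OCOC)c(C(=O)/C=C/c2ccc(OCOC)cc2OCOC)c(OC2CCCCO2)c(C[C@@H](CC=C(C)C)C(C)=C)c1OCOC
F3 | step 12 | {(2R,3S)-3-[2,4-bis(methoxymethoxy)phenyl]oxiran-2-yl}{5-[3-methyl-3-(oxan-2-yloxy)butyl]-4,6-bis(methoxymethoxy)-3-[(2R)-5-methyl-2-(prop-1-en-2-yl)hex-4-en-1-yl]-2-(oxan-2-yloxy)phenyl}methanone | CC(C)(OC1CCCCO1)CCc1c(OCOC)c(C(=O)[C@@H]2O[C@H]2c2ccc(OCOC)cc2OCOC)c(OC2CCCCO2)c(C[C@@H](CC=C(C)C)C(C)=C)c1OCOC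
F4 | step 8 | 2-{2-iodo-4-[3-methyl-3-(oxan-2-yloxy)butyl]-3,5-bis(methoxymethoxy)phenoxy}oxane | CC(C)(OC1CCCCO1)CCc1c(OCOC)cc(OC2CCCCO2)c(I)c1OCOC
F5 | step 8 | (2S)-1-iodo-5-methyl-2-(prop-1-en-2-yl)hex-4-ene | C=C(C)[C@H](CC=C(C)C)CI
F6 | step 8 | [(2S)-5-methyl-2-(prop-1-en-2-yl)hex-4-en-1-yl]zinc iodide | C=C(C)[C@H](CC=C(C)C)C[Zn]I
F7 | step 9 | 2-chloro-1-{5-[3-methyl-3-(oxan-2-yloxy)butyl]-4,6-bis(methoxymethoxy)-3-[(2R)-5-methyl-2-(prop-1-en-2-yl)hex-4-en-1-yl]-2-(oxan-2-yloxy)phenyl}ethan-1-one | CC(C)(OC1CCCCO1)CCc1c(OCOC)c(C(=O)CCl)c(OC2CCCCO2)c(C[C@@H](CC=C(C)C)C(C)=C)c1OCOC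
F8 | step 9 | 2-oxo-2-{5-[3-methyl-3-(oxan-2-yloxy)butyl]-4,6-bis(methoxymethoxy)-3-[(2R)-5-methyl-2-(prop-1-en-2-yl)hex-4-en-1-yl]-2-(oxan-2-yloxy)phenyl}ethyl formate | CC(C)(OC1CCCCO1)CCc1c(OCOC)c(C(=O)COC=O)c(OC2CCCCO2)c(C[C@@H](CC=C(C)C)C(C)=C)c1OCOC
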